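**Retrosynthetic overview**

1. The tiglates are put on last. The enone comes from the tricyclic ketone by dehydrogenation, 1,2-addition of MeLi and oxidative allylic transposition.
2. Key disconnection: the cyclobutane bond C2–C8 of the tricyclo[5.4.0.0^{2,8}]undecane (longipinane) core is opened to a cis-fused bicyclo[5.4.0]undecene carrying a 2,3-epoxide in the seven-membered ring and a C8=C9 silyl enol ether in the six-membered ring.
3. Enabling feature: the quaternary, methyl-bearing cyclobutane carbon C2 is flanked by the oxygenated C3 with the C3–O bond anti to C2–C8, and C8 is α to C9, which can be held at the ketone level. Across the cis ring fusion C1–C7, the enol carbon C8 and the epoxide carbon C2 stand in a 1,3-diaxial-type relation.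
4. The cycloheptene is closed by ring-closing metathesis, the cyclohexene by a catalytic asymmetric Diels–Alder reaction, the C5 carbinol by reagent-controlled allylboration, and the epoxide from the convex face.
5. Ring order: six-membered ring (step 3), seven-membered ring (step 8), cyclobutane (step 12).

Key step: step 12

Assumption: 1, 2, 5 and 23 are catalogue chemicals; locants follow bicyclo[5.4.0]undecane / tricyclo[5.4.0.0^{2,8}]undecane numbering (C1/C7 ring fusion, C2 methyl-bearing, C3 and C5 oxygenated, C6 gem-dimethyl).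

**Route**

Step 1
Reactants: 1 methyl 2,2-dimethyl-3-oxopropanoate; 2 1-(triphenyl-λ5-phosphanylidene)propan-2-one
Product: 3 methyl (E)-2,2-dimethyl-5-oxohex-3-enoate
Conditions: toluene, 90 °C
Reagents that add atoms: 1-(triphenyl-λ5-phosphanylidene)propan-2-one (2), CC(=O)C=P(c1ccccc1)(c1ccccc1)c1ccccc1
Why: Wittig olefination with a stabilised ylide, which should give the (E)-enone from the non-enolisable α-quaternary aldehyde.

Step 2
Reactants: 3 methyl (E)-2,2-dimethyl-5-oxohex-3-enoate
Product: 4 methyl (E)-5-(tert-butyldimethylsilyloxy)-2,2-dimethylhexa-3,5-dienoate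
Conditions: TBSOTf, Et3N, CH2Cl2, 0 °C
Reagents that add atoms: tert-butyldimethylsilyl trifluoromethanesulfonate, CC(C)(C)[Si](C)(C)OS(=O)(=O)C(F)(F)F
Why: Soft enolisation and O-silylation of the methyl ketone, the only enolisable site, should give the 2-silyloxy-1,3-diene with the (E)-alkene retained.

Step 3
Reactants: 4 methyl (E)-5-(tert-butyldimethylsilyloxy)-2,2-dimethylhexa-3,5-dienoate; 5 but-3-en-2-one
Product: 6 methyl 2-[(1S,6R)-6-acetyl-3-(tert-butyldimethylsilyloxy)cyclohex-2-en-1-yl]-2-methylpropanoate (cis)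
Conditions: (S)-o-tolyl-CBS-oxazaborolidine activated with Tf2NH (20 mol%; the mirror-image catalyst if the facial sense proves opposite), CH2Cl2, −78 → −40 °C
Reagents that add atoms: but-3-en-2-one (5), CC(=O)C=C
Why: Catalytic enantioselective Diels–Alder reaction in which the 1-alkyl and 3-silyloxy groups of the diene both place the acetyl carbon next to C1 of the new ring, the endo transition state sets acetyl and the tert-alkyl group cis, and the chiral boron cation should block one face of the s-cis enone so that the diene adds to the Cα Si face.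

Step 4
Reactants: 6 Diels–Alder adduct
Product: 7 methyl 2-[cis-3-(tert-butyldimethylsilyloxy)-6-(prop-1-en-2-yl)cyclohex-2-en-1-yl]-2-methylpropanoate (ring configuration as in 6)
Conditions: Ph3PCH3Br, KN(SiMe3)2, THF, −78 → 0 °C
Reagents that add atoms: methylenetriphenylphosphorane, C=P(c1ccccc1)(c1ccccc1)c1ccccc1
Why: Wittig methylenation, chemoselective for the methyl ketone over the hindered α-quaternary ester and run cold so that the stereocentre α to the ketone should not epimerise.

Step 5
Reactants: 7 isopropenyl ester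
Product: 8 2-[cis-3-(tert-butyldimethylsilyloxy)-6-(prop-1-en-2-yl)cyclohex-2-en-1-yl]-2-methylpropanal
Conditions: i-Bu2AlH (1.1 equiv), CH2Cl2, −78 °C; aqueous potassium sodium tartrate
Reagents that add atoms: none
Why: Partial ester reduction with i-Bu2AlH, where the hindered aluminium hemiacetal of the α-quaternary ester should persist at −78 °C and release the aldehyde on work-up.

Step 6
Reactants: 8 aldehyde
Product: 10 (3R)-2-methyl-2-[cis-3-(tert-butyldimethylsilyloxy)-6-(prop-1-en-2-yl)cyclohex-2-en-1-yl]hex-5-en-3-ol, via borinate ester 9 (not isolated)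
Conditions: (+)-B-allylbis(isopinocampheyl)borane (from (−)-α-pinene), Et2O, −78 °C; then NaOH, H2O2, 0 °C
Reagents that add atoms: (+)-B-allylbis(isopinocampheyl)borane, C=CCB([C@@H]1[C@@H](C)[C@@H]2C[C@H](C1)C2(C)C)[C@@H]1[C@@H](C)[C@@H]2C[C@H](C1)C2(C)C
Why: Brown allylboration through a chair transition state, a reagent-controlled Re-face addition that should set the (R)-carbinol regardless of the remote ring stereocentres.

Step 7
Reactants: 10 homoallylic alcohol
Product: 11 tert-butyldimethylsilyl ether of 10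
Conditions: TBSOTf, 2,6-lutidine, CH2Cl2, −78 → 0 °C
Reagents that add atoms: tert-butyldimethylsilyl trifluoromethanesulfonate, CC(C)(C)[Si](C)(C)OS(=O)(=O)C(F)(F)F
Why: O-Silylation of a hindered secondary alcohol with a silyl triflate.

Step 8
Reactants: 11 triene
Product: 12 cis-fused 5,9-bis(tert-butyldimethylsilyloxy)-2,6,6-trimethylbicyclo[5.4.0]undeca-2,8-diene
Conditions: second-generation Grubbs catalyst (5 mol%), CH2Cl2, 40 °C
Reagents that add atoms: none
Why: Ring-closing olefin metathesis between the isopropenyl group and the terminal allyl alkene, which are cis on the cyclohexene, should close the cycloheptene with its trisubstituted C2=C3 bond and leave the hindered enol ether alone.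

Step 9
Reactants: 12 bicyclic silyl enol ether
Product: 14 cis-fused 5-(tert-butyldimethylsilyloxy)-2,6,6-trimethylbicyclo[5.4.0]undeca-2,8-dien-9-yl acetate, via lithium enolate 13 (not isolated)
Conditions: MeLi (1.2 equiv), THF, 0 → 23 °C; then Ac2O, −78 → 0 °C
Reagents that add atoms: acetic anhydride, CC(=O)OC(C)=O
Why: Regiospecific cleavage of the silyl enol ether to its lithium enolate and O-acetylation; the enol acetate keeps the C8=C9 position fixed by the cycloaddition but is far less nucleophilic towards peracid.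

Step 10
Reactants: 14 enol acetate
Product: 15 2,3-epoxide of 14 (oxygen on the face of the two ring-fusion hydrogens)
Conditions: mCPBA (1.05 equiv), NaHCO3, CH2Cl2, −20 °C
Reagents that add atoms: 3-chloroperoxybenzoic acid, OOC(=O)c1cccc(Cl)c1
Why: Prilezhaev epoxidation, in which the trisubstituted C2=C3 alkene should react much faster than the enol acetate and the peracid should approach the convex face, anti to the allylic C1–C11 bond and to the C5 silyloxy group, setting C2 and C3.

Step 11
Reactants: 15 epoxy enol acetate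
Product: 17 cis-fused 2,3-epoxy-5,9-bis(tert-butyldimethylsilyloxy)-2,6,6-trimethylbicyclo[5.4.0]undec-8-ene, via lithium enolate 16 (not isolated)
Conditions: MeLi (2.2 equiv), THF, −40 → 0 °C; then TBSCl, DMPU, −78 → 0 °C
Reagents that add atoms: tert-butyldimethylsilyl chloride, CC(C)(C)[Si](C)(C)Cl
Why: Enol acetate cleavage by two equivalents of MeLi gives the regiodefined lithium enolate, which is O-silylated; the trisubstituted epoxide should be inert to MeLi at this temperature.

Step 12
Reactants: 17 epoxy silyl enol ether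
Product: 18 3,5-bis(tert-butyldimethylsilyloxy)-2,6,6-trimethyltricyclo[5.4.0.0^{2,8}]undecan-9-one
Conditions: TBSOTf (0.2 equiv), 2,6-di-tert-butyl-4-methylpyridine (0.3 equiv), CH2Cl2, −78 → −40 °C
Reagents that add atoms: none
Why: Proposed new method: the silyl cation binds the epoxide oxygen, the enol-ether carbon C8 attacks the tertiary epoxide carbon C2 from the rear, and the oxocarbenium ion formed at C9 passes its silyl group to the next epoxide, so that 17 isomerises to 18 with the silyl group on O3. The closest known reaction types are the Lewis-acid (Mukaiyama-type) opening of epoxides by silyl enol ethers and the exo-selective Stork epoxynitrile cyclisation, which gives cyclobutanes in preference to cyclopentanes; the biosynthetic himachalyl-to-longipinyl cation closure is the natural model, but a cyclobutane has not been closed this way at a tertiary epoxide carbon. The cyclobutane C1–C2–C8–C7 closes in the 4-exo-tet mode. C2 is set by inversion and therefore by the epoxide configuration, C8 by the fact that only the concave face of the enol ether can reach C2 (pseudo-axial on C1) across the cis ring fusion, and C3 is retained. The step needs attack at C2 rather than at C3 (5-endo) and C–C bond formation rather than hydride shift or proton loss; the cation-stabilising tertiary C2, the collinear O–C2···C8 alignment available only for exo attack, the low temperature and the hindered base should secure this. Release of epoxide strain and formation of the C9 carbonyl should offset the cyclobutane strain.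

Step 13
Reactants: 18 tricyclic ketone
Product: 19 3,5-bis(tert-butyldimethylsilyloxy)-2,6,6-trimethyltricyclo[5.4.0.0^{2,8}]undec-10-en-9-one
Conditions: IBX (2 equiv), DMSO–fluorobenzene, 70 °C
Reagents that add atoms: none
Why: IBX-mediated α,β-dehydrogenation of a ketone, regiospecific because only C10 can enolise, C8 being a bridgehead of the bicyclo[3.1.1]heptanone.

Step 14
Reactants: 19 enone
Product: 20 3,5-bis(tert-butyldimethylsilyloxy)-2,6,6,9-tetramethyltricyclo[5.4.0.0^{2,8}]undec-10-en-9-ol
Conditions: MeLi, Et2O, −78 °C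
Reagents that add atoms: methyllithium, [Li]C
Why: 1,2-Addition of an organolithium to the enone carbonyl, expected from the face of the hydrogen-bearing C7 bridge; the new carbinol centre is destroyed in the next step.

Step 15
Reactants: 20 tertiary allylic alcohol
Product: 21 3,5-bis(tert-butyldimethylsilyloxy)-2,6,6,9-tetramethyltricyclo[5.4.0.0^{2,8}]undec-9-en-11-one
Conditions: pyridinium chlorochromate (3 equiv), 4 Å molecular sieves, CH2Cl2, 23 °C
Reagents that add atoms: pyridinium chlorochromate, [O-][Cr](=O)(=O)Cl.c1cc[nH+]cc1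
Why: Babler–Dauben oxidative transposition, in which the tertiary allylic chromate ester undergoes a [3,3] shift and the resulting secondary allylic chromate is oxidised to the enone, as in the conversion of pin-3-en-2-ol into verbenone.

Step 16
Reactants: 21 bis-silyl enone
Product: 22 (1R,2R,3R,5R,7S,8R)-3,5-dihydroxy-2,6,6,9-tetramethyltricyclo[5.4.0.0^{2,8}]undec-9-en-11-one
Conditions: HF·pyridine, pyridine, THF, 0 → 23 °C
Reagents that add atoms: none
Why: Fluoride-mediated desilylation under non-basic conditions that the enone should tolerate.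

Step 17
Reactants: 22 diol; 23 (E)-2-methylbut-2-enoyl chloride
Product: 24 (1R,2R,3R,5R,7S,8R)-2,6,6,9-tetramethyl-11-oxotricyclo[5.4.0.0^{2,8}]undec-9-ene-3,5-diyl bis[(E)-2-methylbut-2-enoate] (target)
Conditions: 23 (4 equiv), pyridine, DMAP (20 mol%), CH2Cl2, 40 °C
Reagents that add atoms: (E)-2-methylbut-2-enoyl chloride (23), C/C=C(\C)C(Cl)=O
Why: DMAP-catalysed acylation of the two hindered secondary alcohols through the acylpyridinium ion, the (E)-geometry of the tigloyl group being the stable one.

**Compound list**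

1 | methyl 2,2-dimethyl-3-oxopropanoate | COC(=O)C(C)(C)C=O | starting material
2 | 1-(triphenyl-λ5-phosphanylidene)propan-2-one | CC(=O)C=P(c1ccccc1)(c1ccccc1)c1ccccc1 | starting material
3 | methyl (E)-2,2-dimethyl-5-oxohex-3-enoate | COC(=O)C(C)(C)/C=C/C(C)=O | intermediate
4 | methyl (E)-5-(tert-butyldimethylsilyloxy)-2,2-dimethylhexa-3,5-dienoate | COC(=O)C(C)(C)/C=C/C(=C)O[Si](C)(C)C(C)(C)C | intermediate
5 | but-3-en-2-one | CC(=O)C=C | starting material
6 | methyl 2-[(1S,6R)-6-acetyl-3-(tert-butyldimethylsilyloxy)cyclohex-2-en-1-yl]-2-methylpropanoate | COC(=O)C(C)(C)[C@H]1C=C(O[Si](C)(C)C(C)(C)C)CC[C@H]1C(C)=O | intermediate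
7 | methyl 2-[cis-3-(tert-butyldimethylsilyloxy)-6-(prop-1-en-2-yl)cyclohex-2-en-1-yl]-2-methylpropanoate | COC(=O)C(C)(C)[C@H]1C=C(O[Si](C)(C)C(C)(C)C)CC[C@H]1C(C)=C | intermediate
8 | 2-[cis-3-(tert-butyldimethylsilyloxy)-6-(prop-1-en-2-yl)cyclohex-2-en-1-yl]-2-methylpropanal | O=CC(C)(C)[C@H]1C=C(O[Si](C)(C)C(C)(C)C)CC[C@H]1C(C)=C | intermediate
9 | bis(isopinocampheyl)borinate ester of 10 | C=CC[C@@H](OB([C@@H]1[C@@H](C)[C@@H]2C[C@H](C1)C2(C)C)[C@@H]1[C@@H](C)[C@@H]2C[C@H](C1)C2(C)C)C(C)(C)[C@H]1C=C(O[Si](C)(C)C(C)(C)C)CC[C@H]1C(C)=C | intermediate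
10 | (3R)-2-methyl-2-[cis-3-(tert-butyldimethylsilyloxy)-6-(prop-1-en-2-yl)cyclohex-2-en-1-yl]hex-5-en-3-ol | C=CC[C@@H](O)C(C)(C)[C@H]1C=C(O[Si](C)(C)C(C)(C)C)CC[C@H]1C(C)=C | intermediate
11 | tert-butyldimethylsilyl ether of 10 | C=CC[C@@H](O[Si](C)(C)C(C)(C)C)C(C)(C)[C@H]1C=C(O[Si](C)(C)C(C)(C)C)CC[C@H]1C(C)=C | intermediate
12 | cis-fused 5,9-bis(tert-butyldimethylsilyloxy)-2,6,6-trimethylbicyclo[5.4.0]undeca-2,8-diene | CC(C)(C)[Si](C)(C)O[C@@H]1CC=C(C)[C@@H]2CCC(O[Si](C)(C)C(C)(C)C)=C[C@@H]2C1(C)C | intermediate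
13 | lithium C8=C9 enolate from 12 | CC(C)(C)[Si](C)(C)O[C@@H]1CC=C(C)[C@@H]2CCC(O[Li])=C[C@@H]2C1(C)C | intermediate
14 | cis-fused 5-(tert-butyldimethylsilyloxy)-2,6,6-trimethylbicyclo[5.4.0]undeca-2,8-dien-9-yl acetate | CC(C)(C)[Si](C)(C)O[C@@H]1CC=C(C)[C@@H]2CCC(OC(C)=O)=C[C@@H]2C1(C)C | intermediate
15 | 2,3-epoxide of 14 | CC(C)(C)[Si](C)(C)O[C@@H]1C[C@H]2O[C@@]2(C)[C@@H]3CCC(OC(C)=O)=C[C@@H]3C1(C)C | intermediate
16 | lithium C8=C9 enolate from 15 | CC(C)(C)[Si](C)(C)O[C@@H]1C[C@H]2O[C@@]2(C)[C@@H]3CCC(O[Li])=C[C@@H]3C1(C)C | intermediate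
17 | cis-fused 2,3-epoxy-5,9-bis(tert-butyldimethylsilyloxy)-2,6,6-trimethylbicyclo[5.4.0]undec-8-ene | CC(C)(C)[Si](C)(C)O[C@@H]1C[C@H]2O[C@@]2(C)[C@@H]3CCC(O[Si](C)(C)C(C)(C)C)=C[C@@H]3C1(C)C | intermediate
18 | 3,5-bis(tert-butyldimethylsilyloxy)-2,6,6-trimethyltricyclo[5.4.0.0^{2,8}]undecan-9-one | CC(C)(C)[Si](C)(C)O[C@@H]1C[C@@H](O[Si](C)(C)C(C)(C)C)[C@@]2(C)[C@@H]3CCC(=O)[C@H]2[C@@H]3C1(C)C | intermediate
19 | 3,5-bis(tert-butyldimethylsilyloxy)-2,6,6-trimethyltricyclo[5.4.0.0^{2,8}]undec-10-en-9-one | CC(C)(C)[Si](C)(C)O[C@@H]1C[C@@H](O[Si](C)(C)C(C)(C)C)[C@@]2(C)[C@@H]3C=CC(=O)[C@H]2[C@@H]3C1(C)C | intermediate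
20 | 3,5-bis(tert-butyldimethylsilyloxy)-2,6,6,9-tetramethyltricyclo[5.4.0.0^{2,8}]undec-10-en-9-ol | CC(C)(C)[Si](C)(C)O[C@@H]1C[C@@H](O[Si](C)(C)C(C)(C)C)[C@@]2(C)[C@@H]3C=C[C@](C)(O)[C@H]2[C@@H]3C1(C)C | intermediate
21 | 3,5-bis(tert-butyldimethylsilyloxy)-2,6,6,9-tetramethyltricyclo[5.4.0.0^{2,8}]undec-9-en-11-one | CC(C)(C)[Si](C)(C)O[C@@H]1C[C@@H](O[Si](C)(C)C(C)(C)C)[C@@]2(C)[C@@H]3C(=O)C=C(C)[C@H]2[C@@H]3C1(C)C | intermediate
22 | (1R,2R,3R,5R,7S,8R)-3,5-dihydroxy-2,6,6,9-tetramethyltricyclo[5.4.0.0^{2,8}]undec-9-en-11-one | O[C@@H]1C[C@@H](O)[C@@]2(C)[C@@H]3C(=O)C=C(C)[C@H]2[C@@H]3C1(C)C | intermediate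
23 | (E)-2-methylbut-2-enoyl chloride | C/C=C(\C)C(Cl)=O | starting material
24 | (1R,2R,3R,5R,7S,8R)-2,6,6,9-tetramethyl-11-oxotricyclo[5.4.0.0^{2,8}]undec-9-ene-3,5-diyl bis[(E)-2-methylbut-2-enoate] | C/C=C(\C)C(=O)O[C@@H]1C[C@@H](OC(=O)/C(C)=C/C)[C@@]2(C)[C@@H]3C(=O)C=C(C)[C@H]2[C@@H]3C1(C)C | target

**Step count and risks**

Total step count: 17. Longest linear sequence: 17 steps (from 1).

Steps most likely to fail:

1. Step 12 (proposed new method). The reactive conformer, with the epoxide carbon pseudo-axial and collinear for rear attack, may be too sparsely populated, so that the silylated epoxide is lost by hydride shift or proton loss before the strained ring closes. The fallback uses known reactions and sets out from 15. Anhydrous HCl in Et2O at −30 °C should open the epoxide in Markovnikov, anti fashion to the tertiary chloride with a free C3 hydroxyl, chlorohydrin F1. TBSOTf and 2,6-lutidine give its silyl ether F2. AgOTf with 2,6-di-tert-butylpyridine in CH2Cl2 at −40 °C ionises the tertiary chloride, and the cation, which needs no collinear leaving group, is captured on its only accessible face by the enol acetate carbon C8 (silver-assisted SN1 α-tert-alkylation of an enol derivative, Reetz type), with loss of the acetyl group on work-up. This comes back to the route at 18.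

2. Step 3. Enantio- and endo-selectivity may erode, or a stepwise Mukaiyama–Michael addition may intervene, with the hindered 1-tert-alkyl diene under the cationic boron catalyst. The fallback replaces asymmetric catalysis by resolution and sets out from 4. A Me2AlCl-promoted Diels–Alder reaction with 5 gives the racemic cis adduct, that is 6 together with its enantiomer F3. Steps 4 and 5 carried out on the racemate give 7 with its enantiomer F4 and 8 with its enantiomer F5. The allylboration of step 6 then acts as a reagent-controlled resolution: 8 gives 10, while F5 gives, via the borinate F6, the diastereomeric alcohol F7, which is removed by chromatography. The route is rejoined at 10.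

3. Step 15. The tertiary allylic chromate next to the cyclobutane may ionise, leading to Wagner–Meerwein ring expansion or fragmentation instead of the [3,3] shift. The fallback sets out from 18 and bypasses steps 13 to 15. KN(SiMe3)2 and PhNTf2 give the enol triflate F8 (only C10 can enolise). MeMgBr with Fe(acac)3 in THF/NMP gives the trisubstituted alkene F9. Allylic oxidation at C11 with CrO3·3,5-dimethylpyrazole in CH2Cl2 at −20 °C (the α-pinene to verbenone transformation) returns to the route at 21.

**Further compounds**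

F1 | step 12 | cis-fused 2-chloro-3-hydroxy-5-(tert-butyldimethylsilyloxy)-2,6,6-trimethylbicyclo[5.4.0]undec-8-en-9-yl acetate | CC(C)(C)[Si](C)(C)O[C@@H]1C[C@@H](O)[C@@](Cl)(C)[C@@H]2CCC(OC(C)=O)=C[C@@H]2C1(C)C
F2 | step 12 | tert-butyldimethylsilyl ether of F1 | CC(C)(C)[Si](C)(C)O[C@@H]1C[C@@H](O[Si](C)(C)C(C)(C)C)[C@@](Cl)(C)[C@@H]2CCC(OC(C)=O)=C[C@@H]2C1(C)C
F3 | step 3 | enantiomer of 6 | COC(=O)C(C)(C)[C@@H]1C=C(O[Si](C)(C)C(C)(C)C)CC[C@@H]1C(C)=O
F4 | step 3 | enantiomer of 7 | COC(=O)C(C)(C)[C@@H]1C=C(O[Si](C)(C)C(C)(C)C)CC[C@@H]1C(C)=C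
F5 | step 3 | enantiomer of 8 | O=CC(C)(C)[C@@H]1C=C(O[Si](C)(C)C(C)(C)C)CC[C@@H]1C(C)=C
F6 | step 3 | bis(isopinocampheyl)borinate ester of F7 | C=CC[C@@H](OB([C@@H]1[C@@H](C)[C@@H]2C[C@H](C1)C2(C)C)[C@@H]1[C@@H](C)[C@@H]2C[C@H](C1)C2(C)C)C(C)(C)[C@@H]1C=C(O[Si](C)(C)C(C)(C)C)CC[C@@H]1C(C)=C
F7 | step 3 | diastereomer of 10 with the enantiomeric ring and the same (R)-carbinol | C=CC[C@@H](O)C(C)(C)[C@@H]1C=C(O[Si](C)(C)C(C)(C)C)CC[C@@H]1C(C)=C
F8 | step 15 | 3,5-bis(tert-butyldimethylsilyloxy)-2,6,6-trimethyltricyclo[5.4.0.0^{2,8}]undec-9-en-9-yl trifluoromethanesulfonate | CC(C)(C)[Si](C)(C)O[C@@H]1C[C@@H](O[Si](C)(C)C(C)(C)C)[C@@]2(C)[C@@H]3CC=C(OS(=O)(=O)C(F)(F)F)[C@H]2[C@@H]3C1(C)C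
F9 | step 15 | 3,5-bis(tert-butyldimethylsilyloxy)-2,6,6,9-tetramethyltricyclo[5.4.0.0^{2,8}]undec-9-ene | CC(C)(C)[Si](C)(C)O[C@@H]1C[C@@H](O[Si](C)(C)C(C)(C)C)[C@@]2(C)[C@@H]3CC=C(C)[C@H]2[C@@H]3C1(C)C
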